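We read each flask at 30 min and ask how much bis adduct stands in it as the substrate charge climbs while the reagent charge stays the same.

    substrate + reagent → mono adduct (k1 = 0.0209 M⁻¹ s⁻¹)
    reagent + bis adduct → triple product (k2 = 0.0615 M⁻¹ s⁻¹)
    substrate + bis adduct → side product (k3 = 0.0385 M⁻¹ s⁻¹)
    reagent + mono adduct → bis adduct (k4 = 0.0118 M⁻¹ s⁻¹)

common to all: reagent 19.0 mM; time 30 min
- midnight: substrate 10 mM
- summer: substrate 20 mM
- dawn: substrate 40 mM
- autumn: substrate 80 mM

* [bis adduct] at the end for midnight, summer, dawn, autumn, in this order
* the shape of the row from first to last (hardly changes / rises all the way / rises, then falls / falls all the way / falls, then rises)

- percent here means substrate units held: one side product counts as two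
- "hardly changes" means that all values lie within two and a half points (for a concentration: within two and a half percent of the largest)
- run time (midnight): 30 min

We draw by hand the end value of c_bis adduct against the substrate charge. At the left end the curve climbs, since mono adduct, the source of bis adduct, is made at the start of midnight at 0.238 mM min⁻¹, and in summer at twice that. Bis adduct has two exits: to triple product with reagent, and to side product with substrate. The knee should lie where they are equally fast, and that is our zero of the scale. We call it the even charge, the substrate concentration that removes bis adduct as fast as the reagent charge does, 0.0615 M⁻¹ s⁻¹ times c_reagent divided by 0.0385 M⁻¹ s⁻¹, which is 30.4 mM. Midnight lies below it: there the half-life of bis adduct by the reagent exit alone, with concentrations as charged, is 9.9 min, shorter than the 30 min by the substrate exit alone. Summer also lies below the even charge, while dawn lies above it, and autumn stands at 2.64 times it.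

But reckoned with the reagent standing at a later moment instead of the charge, the even charge is smaller in step with that reagent. In autumn, with substrate in excess, we treat the reagent as decaying in a pseudo-first-order way: holding the substrate at its charge and counting step 1 alone, the estimated fraction of reagent left at the end is about 4.93 %. At a given c_mono adduct, the making of bis adduct also falls in step with the reagent, so we commit to a row that rises and then falls, turning somewhat below the even charge. We attempt no end concentrations by hand.

The forecast gave 0.4 mM, 0.55 mM, 0.47 mM and 0.14 mM, a row that rises, then falls, holding that at high substrate “the reagent runs out and the excess substrate consumes bis adduct as side product”.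

The flasks give 0.383 mM, 0.535 mM, 0.470 mM and 0.142 mM, a row that rises, then falls, with its turn at 25 mM, against the even charge of 30.4 mM. Scaling the even charge by the reagent left at the end gives 21.5 mM for midnight, where 5.41 mM of substrate stands. The same scaling gives 1.84 mM for autumn, where 62.5 mM of substrate stands.

The numbers of this flask come from no measurement, and the outcome is calculated.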